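**Retrosynthetic overview**
- The target is unmasked last from its 3'-O-benzyl ether by hydrogenolysis.
- The pyranone ring is the only ring built: it is closed (O1–C2) by iodine/DMSO oxidative cyclisation of a 2'-hydroxychalcone.
- The chalcone Cα–Cβ bond is the key C–C bond, formed by an intermolecular Claisen–Schmidt aldol condensation of 2'-hydroxy-4',5',6'-trimethoxyacetophenone with 3-benzyloxy-4,5-dimethoxybenzaldehyde.
- The ketone comes from 3,4,5-trimethoxyphenol by C-acetylation; the aldehyde comes from 5-bromovanillin by Cu hydroxylation, selective 4-O-methylation and 3-O-benzylation.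
- Both benzene rings are bought; the fragments are made separately and joined in the aldol step.

Assumption: the target SMILES has no stereocentre, so the compound is achiral and no enantiocontrol is needed; the only stereo-element in the route is the E-alkene of chalcone 9, which disappears on cyclisation.

**Step 1**
Reactants: 1 3,4,5-trimethoxyphenol
Product: 3 1-(6-hydroxy-2,3,4-trimethoxyphenyl)ethanone, via difluoroboron chelate 2 (not isolated)
Conditions: AcOH, BF3·OEt2 (3 equiv), 90 °C, 3 h; then 10% aq NaOAc, rt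
Reagents that add atoms: acetic acid, CC(=O)O
Why: BF3-promoted Friedel–Crafts (Nencki-type) C-acylation takes place at one of the two equivalent free positions ortho to the OH of the symmetric phenol, giving the ketone as its BF2 chelate, which aqueous acetate hydrolyses.

**Step 2**
Reactants: 4 3-bromo-4-hydroxy-5-methoxybenzaldehyde (5-bromovanillin)
Product: 5 3,4-dihydroxy-5-methoxybenzaldehyde (5-hydroxyvanillin)
Conditions: NaOH (8 equiv), Cu powder (5 mol%), H2O, reflux, N2, 24 h; then HCl to pH 2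
Reagents that add atoms: sodium hydroxide, [Na+].[OH-]
Why: Copper-catalysed Ullmann-type hydroxylation replaces the aryl bromide, while the para-phenoxide deactivates the aldehyde towards Cannizzaro reaction in hot alkali.

**Step 3**
Reactants: 5 3,4-dihydroxy-5-methoxybenzaldehyde
Product: 6 3-hydroxy-4,5-dimethoxybenzaldehyde
Conditions: Me2SO4 (1.05 equiv), Na2CO3 (1.1 equiv), acetone, reflux, 5 h
Reagents that add atoms: dimethyl sulfate, COS(=O)(=O)OC
Why: Regioselective Williamson O-methylation: the 4-OH para to the formyl group is much more acidic than the 3-OH, so a weak carbonate base and one equivalent of alkylating agent form and methylate only the 4-phenoxide.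

**Step 4**
Reactants: 6 3-hydroxy-4,5-dimethoxybenzaldehyde
Product: 7 3-(benzyloxy)-4,5-dimethoxybenzaldehyde
Conditions: BnBr (1.2 equiv), K2CO3 (1.5 equiv), DMF, 60 °C, 4 h
Reagents that add atoms: benzyl bromide, BrCc1ccccc1
Why: Williamson ether synthesis on the only remaining phenol masks it as a benzyl ether that is stable to the strong base of the aldol step and to I2/DMSO.

**Step 5**
Reactants: 3 1-(6-hydroxy-2,3,4-trimethoxyphenyl)ethanone; 7 3-(benzyloxy)-4,5-dimethoxybenzaldehyde
Product: 9 (E)-3-[3-(benzyloxy)-4,5-dimethoxyphenyl]-1-(6-hydroxy-2,3,4-trimethoxyphenyl)prop-2-en-1-one, via aldol adduct 8 (not isolated)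
Conditions: 50% aq KOH (10 equiv), EtOH, rt, 48 h; then 2 M HCl, 0 °C
Reagents that add atoms: none
Why: Claisen–Schmidt (crossed aldol) condensation: the enolate of methyl ketone 3 adds to non-enolisable aldehyde 7, and E1cB dehydration of the β-hydroxy ketone gives the thermodynamically favoured E-enone.

**Step 6**
Reactants: 9 (E)-3-[3-(benzyloxy)-4,5-dimethoxyphenyl]-1-(6-hydroxy-2,3,4-trimethoxyphenyl)prop-2-en-1-one
Product: 12 2-[3-(benzyloxy)-4,5-dimethoxyphenyl]-5,6,7-trimethoxy-4H-chromen-4-one, via flavanone 10 (not isolated), via 3-iodoflavanone 11 (not isolated)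
Conditions: I2 (10 mol%), DMSO, 125 °C, 3 h; then aq Na2S2O3
Reagents that add atoms: none
Why: Iodine-catalysed oxidative cyclisation: intramolecular oxa-Michael addition of the 2'-OH gives the flavanone, α-iodination and loss of HI give the flavone, and DMSO reoxidises HI to I2 as terminal oxidant.

**Step 7**
Reactants: 12 2-[3-(benzyloxy)-4,5-dimethoxyphenyl]-5,6,7-trimethoxy-4H-chromen-4-one
Product: 13 2-(3-hydroxy-4,5-dimethoxyphenyl)-5,6,7-trimethoxy-4H-chromen-4-one
Conditions: H2 (1 atm), 10% Pd/C, EtOAc/MeOH 1:1, rt, 3 h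
Reagents that add atoms: none
Why: Catalytic hydrogenolysis cleaves the benzyl aryl ether, while the conjugated pyranone C2=C3 bond and the aryl methyl ethers (including the acid-labile 5-OMe) are untouched at 1 atm and room temperature.

**Compound list**
1 | 3,4,5-trimethoxyphenol | COc1cc(O)cc(OC)c1OC | starting material
2 | 2,2-difluoro-5,6,7-trimethoxy-4-methyl-1,3,2-benzodioxaborinine chelate (BF2 chelate of 3) | CC1=[O+][B-](F)(F)Oc2cc(OC)c(OC)c(OC)c21 | intermediate (not isolated)
3 | 1-(6-hydroxy-2,3,4-trimethoxyphenyl)ethanone | CC(=O)c1c(O)cc(OC)c(OC)c1OC | intermediate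
4 | 3-bromo-4-hydroxy-5-methoxybenzaldehyde (5-bromovanillin) | COc1cc(C=O)cc(Br)c1O | starting material
5 | 3,4-dihydroxy-5-methoxybenzaldehyde | COc1cc(C=O)cc(O)c1O | intermediate
6 | 3-hydroxy-4,5-dimethoxybenzaldehyde | COc1cc(C=O)cc(O)c1OC | intermediate
7 | 3-(benzyloxy)-4,5-dimethoxybenzaldehyde | COc1cc(C=O)cc(OCc2ccccc2)c1OC | intermediate
8 | 3-[3-(benzyloxy)-4,5-dimethoxyphenyl]-3-hydroxy-1-(6-hydroxy-2,3,4-trimethoxyphenyl)propan-1-one (racemic aldol adduct) | COc1cc(C(O)CC(=O)c2c(O)cc(OC)c(OC)c2OC)cc(OCc2ccccc2)c1OC | intermediate (not isolated)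
9 | (E)-3-[3-(benzyloxy)-4,5-dimethoxyphenyl]-1-(6-hydroxy-2,3,4-trimethoxyphenyl)prop-2-en-1-one | COc1cc(/C=C/C(=O)c2c(O)cc(OC)c(OC)c2OC)cc(OCc2ccccc2)c1OC | intermediate
10 | 2-[3-(benzyloxy)-4,5-dimethoxyphenyl]-5,6,7-trimethoxychroman-4-one (racemic flavanone) | COc1cc(C2CC(=O)c3c(OC)c(OC)c(OC)cc3O2)cc(OCc2ccccc2)c1OC | intermediate (not isolated)
11 | 2-[3-(benzyloxy)-4,5-dimethoxyphenyl]-3-iodo-5,6,7-trimethoxychroman-4-one (racemic, diastereomer mixture) | COc1cc(C2Oc3cc(OC)c(OC)c(OC)c3C(=O)C2I)cc(OCc2ccccc2)c1OC | intermediate (not isolated)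
12 | 2-[3-(benzyloxy)-4,5-dimethoxyphenyl]-5,6,7-trimethoxy-4H-chromen-4-one | COc1cc(-c2cc(=O)c3c(OC)c(OC)c(OC)cc3o2)cc(OCc2ccccc2)c1OC | intermediate
13 | 2-(3-hydroxy-4,5-dimethoxyphenyl)-5,6,7-trimethoxy-4H-chromen-4-one | COc1cc(-c2cc(=O)c3c(OC)c(OC)c(OC)cc3o2)cc(O)c1OC | target

**Totals**
Total step count: 7.
Longest linear sequence: 6 steps (steps 2, 3, 4, 5, 6, 7, from 4 to 13).

**Three steps most likely to fail**

Step 3 (selective 4-O-methylation; risk of bis-methylation or the wrong mono-ether). The fallback sets out from 4 and comes back at 6, and no longer has to tell two phenols apart. Compound 4 is O-methylated (MeI, K2CO3, DMF) to 3-bromo-4,5-dimethoxybenzaldehyde F1. Miyaura borylation (B2pin2, Pd(dppf)Cl2, KOAc, dioxane, 90 °C) then gives 3,4-dimethoxy-5-(4,4,5,5-tetramethyl-1,3,2-dioxaborolan-2-yl)benzaldehyde F2. Oxidation of the C–B bond (NaBO3·4H2O, THF/H2O, rt) delivers 6.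

Step 5 (aldol condensation; the di-ortho-substituted, electron-rich ketone may condense slowly or partly divert to flavanone). The fallback sets out from 7 (with 3) and comes back at 12, replacing the aldol by an intermolecular Claisen-type C-acylation. Pinnick oxidation of 7 (NaClO2, NaH2PO4, 2-methyl-2-butene, t-BuOH/H2O) gives 3-(benzyloxy)-4,5-dimethoxybenzoic acid F3. Oxalyl chloride with catalytic DMF in CH2Cl2 converts it into 3-(benzyloxy)-4,5-dimethoxybenzoyl chloride F4. The lithium dianion of 3 (LiHMDS 3.5 equiv, THF, −78 °C to rt) is C-acylated by F4 to give 1-[3-(benzyloxy)-4,5-dimethoxyphenyl]-3-(6-hydroxy-2,3,4-trimethoxyphenyl)propane-1,3-dione F5. Cyclodehydration (AcOH, 0.5% H2SO4, 95 °C, 1 h) gives 12.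

Step 6 (oxidative cyclisation; HI formed in situ may cleave the 5-OMe or benzyl ether, or the reaction may stall at the flavanone). The fallback sets out from 9 and comes back at 12 by separating ring closure from oxidation. Chalcone 9 is cyclised by oxa-Michael addition (NaOAc, EtOH, reflux) and flavanone 10 is isolated. It is then dehydrogenated with DDQ (dioxane, reflux) to 12. This detour makes no compound outside the list (entry F0).

**Further compounds**
F1 | step 3 | 3-bromo-4,5-dimethoxybenzaldehyde | COc1cc(C=O)cc(Br)c1OC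
F2 | step 3 | 3,4-dimethoxy-5-(4,4,5,5-tetramethyl-1,3,2-dioxaborolan-2-yl)benzaldehyde | COc1cc(C=O)cc(B2OC(C)(C)C(C)(C)O2)c1OC
F3 | step 5 | 3-(benzyloxy)-4,5-dimethoxybenzoic acid | COc1cc(C(=O)O)cc(OCc2ccccc2)c1OC
F4 | step 5 | 3-(benzyloxy)-4,5-dimethoxybenzoyl chloride | COc1cc(C(=O)Cl)cc(OCc2ccccc2)c1OC
F5 | step 5 | 1-[3-(benzyloxy)-4,5-dimethoxyphenyl]-3-(6-hydroxy-2,3,4-trimethoxyphenyl)propane-1,3-dione | COc1cc(C(=O)CC(=O)c2c(O)cc(OC)c(OC)c2OC)cc(OCc2ccccc2)c1OC
F0 | step 6 | none | none
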